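Cuts: first the C2–O–C15' ester joining half A (13R, vinyl) to half B (13S,14R, diol). Then O8–C13 of ring C in both halves, which leads both back to one (E)-C13=C14 allylic alcohol. Then C13=C14, C1–C2 and C4–C5, then C9–C10 together with C8–O, and last C5–C10.
Enabling feature (labdane numbering; ring B = C5–C10, ring C = O–C8–C9–C11–C12–C13): on ring B the C1 arm on C10, the oxygen on C8 and C11 on C9 share one face. C1 and O8 are 1,3-cis and C5 is the neighbour of C10. C1/O8 can therefore be a bridging γ-lactone and C5 a ketone, which is what a C10 β-keto ester radical gives on closing onto an (E)-C8=C9 olefin with its ester axial.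
Forward: geranylacetone supplies C6–C9, C11–C13, C16 and C17, and an aldol adds C1, C10 and C20. Ring B and the lactone close together, then the C4 arm, H5 and C2 are added and the side chain is extended to C15. Ring C is closed twice from the same alcohol, and the halves are esterified and unmasked.
Stereochemistry: C10 (absolute) comes from 8-phenylmenthyl shielding, C9 from the (E)-olefin in a chair, C8 from the lactone tether and C5 from hydroxyl-directed hydrogenation. C13/C14 come from Sharpless epoxidation with antipodal tartrates and invertive 6-exo opening.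
Key step: step 7

Conventions: the target SMILES reads 5S,8S,9R,10R in both halves, 13R in half A and 13S,14R in half B. β is the face of C20 (also C17, H9 and the C4 arm); α is the face of C1, O8, C11 and H5. Primes mark half B. TMSE = CH2CH2SiMe3.
Assumption: the open face of the C10 radical is taken from the usual 8-phenylmenthyl ester model (ester C=O syn to the carbinol C–H, phenyl stacked on the acyl π system) with the radical in its sickle form (C5=O anti to C1, C1=O syn to C5); this calls for (1S,2R,5S)-(+)-8-phenylmenthol, and if the sense proves opposite the equally available (−)-antipode would be used with no other change.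

Step 1
Reactants: 1 (E)-geranylacetone
Product: 2 geranylacetone ethylene ketal
Conditions: HOCH2CH2OH, p-TsOH·H2O (cat.), toluene, reflux, Dean–Stark
Reagents that add atoms: ethylene glycol, OCCO
Why: Acid-catalysed ketalization with azeotropic removal of water masks the C13 ketone against the enolate, hydride and ylide chemistry ahead and creates no stereocentre.

Step 2
Reactants: 2 geranylacetone ethylene ketal
Product: 4 terminal epoxide ketal (racemic), via bromohydrin 3 (not isolated)
Conditions: NBS, THF/H2O, 0 °C; then K2CO3, MeOH, rt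
Reagents that add atoms: water, O; N-bromosuccinimide, O=C1CCC(=O)N1Br (bromine present in 3 only)
Why: Bromohydrin formation in aqueous THF is selective for the terminal isopropylidene olefin of geranyl-type chains and base closes the epoxide by internal Williamson substitution; the racemic stereocentre is destroyed in step 3.

Step 3
Reactants: 4 terminal epoxide ketal
Product: 5 (4E)-4-methyl-7-(2-methyl-1,3-dioxolan-2-yl)hept-4-enal
Conditions: H5IO6, THF/Et2O, 0 °C, short contact
Reagents that add atoms: none
Why: Periodic acid opens the epoxide to the glycol and cleaves it (Malaprade-type cleavage) to the C5 aldehyde and acetone, and the short contact at 0 °C spares the dioxolane and the (E)-olefin.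

Step 4
Reactants: 6 (+)-8-phenylmenthol; 7 propionyl chloride
Product: 8 (+)-8-phenylmenthyl propionate
Conditions: pyridine, DMAP (cat.), CH2Cl2, 0 °C to rt
Reagents that add atoms: none
Why: DMAP-catalysed acylation of the secondary alcohol with an acid chloride attaches the controller without touching its three stereocentres.

Step 5
Reactants: 8 (+)-8-phenylmenthyl propionate; 5 aldehyde
Product: 9 β-hydroxy ester (mixture at C5 and C10)
Conditions: LiN(i-Pr)2, THF, −78 °C; then 5
Reagents that add atoms: none
Why: Aldol addition of the lithium enolate of 8 to the aldehyde forms C5–C10; the two new stereocentres need no control because C5 is oxidized in step 6 and C10 becomes planar in step 7.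

Step 6
Reactants: 9 β-hydroxy ester
Product: 10 (+)-8-phenylmenthyl α-methyl β-keto ester (C10 epimers)
Conditions: Dess–Martin periodinane, CH2Cl2, 0 °C to rt
Reagents that add atoms: none
Why: Dess–Martin oxidation gives the β-keto ester under non-basic, anhydrous conditions that leave ketal and olefin alone; C10 is a freely enolizing epimer mixture.

Step 7
Reactants: 10 α-methyl β-keto ester
Product: 11 keto γ-lactone, (1S,5S,8R)-1,5-dimethyl-8-[2-(2-methyl-1,3-dioxolan-2-yl)ethyl]-6-oxabicyclo[3.2.1]octane-2,7-dione (labdane 8S,9R,10S; C1, O8 and C11 α)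
Conditions: Mn(OAc)3·2H2O (2.2 equiv), KOAc (2 equiv), degassed AcOH, 25 to 45 °C
Reagents that add atoms: water (of crystallization), O
Why: Proposed new method: Mn(OAc)3 oxidizes the enol of 10 to the planar C10 radical, which adds 6-endo-trig to C9 of the (E)-C8=C9 olefin through a chair with the C5 ketone inside the ring (ring B, C9–C10); a second equivalent oxidizes the tertiary C8 radical to the cation, the axial ester carbonyl oxygen closes on it through a five-membered transition state (γ-lactone, C8–O), and the dioxacarbenium ion so formed is hydrolysed by the water of crystallization with release of 6. The closest known reaction type is the oxidative 6-endo cyclization of α-methyl β-keto esters onto trisubstituted olefins by trivalent manganese, known with 8-phenylmenthyl esters and known to end in lactones when a methyl or ethyl ester traps the tertiary cation; what goes beyond it is the departure of a hindered secondary alkoxy group, for which acyl–oxygen cleavage through the hemiorthoester, driven by relief of 1,3-diaxial compression and by entropy, is invoked in place of SN2 dealkylation. C9 follows from the (E)-olefin, which places C11 equatorial in the chair, and from the axial ester (ketone oxygen anti to the ester carbon), so that C11 and C1 end up cis. C8 is fixed by the tether, because a γ-lactone from C10 to C8 can only bridge 1,3-cis, so O8 arrives on the face of C1 and C17 is left on the face of C20. The absolute configuration at C10 comes from the auxiliary, whose phenyl ring stacks over one face of the radical and leaves the other open to the olefin. The step needs 6-endo over 5-exo closure (secured by the methyl group on C8, which directs attack to C9 and gives a tertiary radical), lactone capture over proton loss or acetate capture (secured by the 1,3-diaxial proximity of the carbonyl and by leaving out Cu(OAc)2) and survival of the dioxolane (secured by the KOAc buffer).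

Step 8
Reactants: 11 keto γ-lactone
Product: 12 C5 enol triflate (C5=C6)
Conditions: KN(SiMe3)2, THF, −78 °C; then N-(5-chloro-2-pyridyl)triflimide, −78 to −20 °C
Reagents that add atoms: N-(5-chloro-2-pyridyl)bis(trifluoromethanesulfonimide), FC(F)(F)S(=O)(=O)N(c1ccc(Cl)cn1)S(=O)(=O)C(F)(F)F
Why: Deprotonation can occur only at C6 because C10 is quaternary, and O-sulfonylation of the potassium enolate (enol triflate synthesis) fixes the C5=C6 olefin; lactone and ketal have no acidic site and no stereocentre is affected.

Step 9
Reactants: 13 2-bromoisobutyryl bromide; 14 2-(trimethylsilyl)ethanol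
Product: 15 TMSE 2-bromo-2-methylpropanoate
Conditions: pyridine, CH2Cl2, 0 °C to rt
Reagents that add atoms: none
Why: Acylation of the primary alcohol by the acid bromide gives a bromo ester whose silylethyl group can be removed at the end by fluoride at silicon, far from the hindered C3 carbonyl.

Step 10
Reactants: 15 TMSE 2-bromo-2-methylpropanoate; 12 enol triflate
Product: 17 ene lactone carrying the C(CH3)2CO2TMSE arm on C5, via zinc enolate 16 (not isolated)
Conditions: Zn dust (Me3SiCl-activated), THF, 40 °C; then 12, Pd(dba)2 (5 mol %), P(t-Bu)3 (6 mol %), THF, 50 °C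
Reagents that add atoms: zinc, [Zn] (present in 16 only)
Why: Zinc insertion gives the Reformatsky reagent, and its cross-coupling with the alkenyl triflate on zerovalent palladium bearing a bulky electron-rich phosphine (Negishi-type α-alkenylation of an ester) forms C4–C5; the mild zinc enolate leaves lactone and ketal untouched and no stereocentre is formed.

Step 11
Reactants: 17 ene lactone
Product: 19 ene diol (C1H2OH and C8–OH, both α), via lactol 18 (not isolated)
Conditions: i-Bu2AlH (1.2 equiv), CH2Cl2, −78 °C; MeOH; then NaBH4, MeOH/THF, 0 °C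
Reagents that add atoms: none
Why: i-Bu2AlH at −78 °C stops at the lactol of the more electrophilic bridged γ-lactone and leaves the acyclic ester next to quaternary C4, and NaBH4 then reduces only the ring-opened hydroxy aldehyde, which frees the C1 and C8 hydroxyls on the α face.

Step 12
Reactants: 19 ene diol
Product: 20 saturated diol (H5 α, C4 arm β)
Conditions: H2 (50 bar), [Ir(cod)(PCy3)(py)]PF6 (10 mol %), CH2Cl2, rt
Reagents that add atoms: none
Why: In this hydroxyl-directed homogeneous hydrogenation the cationic iridium catalyst is bound by the homoallylic C1 and C8 hydroxyls, both α, and delivers H2 to the α face of C5=C6, which sets C5 with the C4 arm trans to the C1 arm.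

Step 13
Reactants: 20 saturated diol
Product: 21 C1 aldehyde with free C8–OH
Conditions: Dess–Martin periodinane, CH2Cl2, 0 °C to rt
Reagents that add atoms: none
Why: Dess–Martin oxidation converts the only oxidizable (primary, neopentyl) alcohol into the aldehyde; with the C4 arm now equatorial the ring holds C1 and O8 diequatorial, so a bridging lactol should not interfere.

Step 14
Reactants: 21 C1 aldehyde
Product: 22 TMSE enol ether C10–CH=CH–OTMSE (E/Z mixture)
Conditions: Me3SiCH2CH2OCH2PPh3Cl, KN(SiMe3)2 (excess), THF, 0 °C; then 21, 0 °C to reflux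
Reagents that add atoms: [2-(trimethylsilyl)ethoxymethyl]triphenylphosphonium chloride, C[Si](C)(C)CCOC[P+](c1ccccc1)(c1ccccc1)c1ccccc1.[Cl-]
Why: Wittig alkoxymethylenation, a standard one-carbon homologation of hindered aldehydes, adds C2 and brings in the silylethyl group at the same time; the E/Z mixture is of no consequence.

Step 15
Reactants: 22 TMSE enol ether
Product: 23 bis-TMSE ester ketal (C2 and C3 esters, C8–OH free)
Conditions: [C5H5NH][CrO3Cl], 4 Å MS, CH2Cl2, rt
Reagents that add atoms: pyridinium chlorochromate, [O-][Cr](=O)(=O)Cl.c1cc[nH+]cc1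
Why: Oxidation of a β-monosubstituted enol ether by pyridinium chlorochromate (electrophilic attack of chromate on the electron-rich olefin, then 1,2-hydride shift) gives the ester directly, here the TMSE ester of C2; the tertiary alcohol and the C3 ester do not react.

Step 16
Reactants: 23 bis-TMSE ester ketal
Product: 24 C13 methyl ketone
Conditions: 1 M HCl, THF, rt
Reagents that add atoms: water, O
Why: Mild aqueous acid hydrolyses the dioxolane while TMSE esters are stable to it, and the equilibrium of the δ-hydroxy ketone with its cyclic hemiketal is harmless because the open form is drained in step 17.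

Step 17
Reactants: 24 C13 methyl ketone
Product: 25 (E)-enoate (ethyl ester at C15)
Conditions: (EtO)2P(O)CH2CO2Et, NaH, THF, 0 °C to rt; chromatographic removal of the (Z)-isomer
Reagents that add atoms: triethyl phosphonoacetate, CCOC(=O)CP(=O)(OCC)OCC
Why: Horner–Wadsworth–Emmons olefination of the unhindered methyl ketone should give mainly the (E)-trisubstituted enoate, and this geometry later fixes the C13/C14 relative configuration.

Step 18
Reactants: 25 (E)-enoate
Product: 26 (E)-allylic alcohol (common precursor of both halves)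
Conditions: i-Bu2AlH (3.2 equiv), CH2Cl2, −78 °C
Reagents that add atoms: none
Why: 1,2-Reduction of the unhindered enoate by i-Bu2AlH at −78 °C should be much faster than attack on the two TMSE esters, each shielded by a neighbouring quaternary carbon (C10 or C4) of the crowded ring.

Step 19
Reactants: 26 (E)-allylic alcohol
Product: 28 half B diol (13S,14R), via epoxy alcohol 27 (not isolated)
Conditions: Ti(OiPr)4 (10 mol %), D-(−)-DIPT (12 mol %), t-BuOOH, 4 Å MS, CH2Cl2, −20 °C; work-up; then CSA (10 mol %), CH2Cl2, 0 °C
Reagents that add atoms: tert-butyl hydroperoxide, CC(C)(C)OO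
Why: Sharpless asymmetric epoxidation with D-(−)-DIPT gives the (13R,14R)-epoxide (sense as for geraniol-type alcohols) and acid-catalysed 6-exo-tet opening by the C8 hydroxyl at tertiary C13 with inversion closes ring C and sets 13S,14R; material of the wrong ring B antipode carried from step 7 becomes a separable diastereomer here.

Step 20
Reactants: 26 (E)-allylic alcohol
Product: 30 half A diol (13R,14S), via epoxy alcohol 29 (not isolated)
Conditions: Ti(OiPr)4 (10 mol %), L-(+)-DIPT (12 mol %), t-BuOOH, 4 Å MS, CH2Cl2, −20 °C; work-up; then CSA (10 mol %), CH2Cl2, 0 °C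
Reagents that add atoms: tert-butyl hydroperoxide, CC(C)(C)OO
Why: The antipodal tartrate gives the (13S,14S)-epoxide by Sharpless asymmetric epoxidation, and the same invertive 6-exo-tet opening by the C8 hydroxyl closes ring C with the 13R configuration of half A.

Step 21
Reactants: 30 half A diol
Product: 31 half A vinyl bis-TMSE ester
Conditions: PPh3, I2, imidazole, toluene, 80 °C
Reagents that add atoms: none
Why: Garegg–Samuelsson-type reductive elimination of the vicinal diol (primary iodide, secondary oxyphosphonium, iodide-induced elimination) gives the C14=C15 vinyl group without touching C13.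

Step 22
Reactants: 31 half A vinyl bis-TMSE ester
Product: 32 half A C2 acid (C3 TMSE ester kept)
Conditions: LiOH·H2O, THF/MeOH/H2O, 45 °C; then dilute HCl, 0 °C
Reagents that add atoms: lithium hydroxide, [Li+].[OH-]
Why: Saponification discriminates by steric hindrance, since hydroxide reaches the C2 ester (CH2 next to C10) but not the C3 ester on quaternary C4, so only the C2 acid is freed.

Step 23
Reactants: 32 half A C2 acid; 28 half B diol
Product: 33 tris-TMSE protected dimer
Conditions: EDC·HCl, DMAP, CH2Cl2, 0 °C to rt
Reagents that add atoms: none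
Why: Carbodiimide/DMAP (Steglich) esterification acylates the primary C15' hydroxyl in preference to the C14' hydroxyl, which is secondary and next to the fully substituted C13'.

Step 24
Reactants: 33 tris-TMSE protected dimer
Product: 34 CNP0271961.3
Conditions: Bu4NF, THF, 0 °C to rt; then dilute HCl, 0 °C
Reagents that add atoms: none
Why: Fluoride attacks silicon and the three TMSE esters fragment to ethylene and Me3SiF irrespective of hindrance at the carbonyl groups, under conditions that spare the C2–O–C15' ester, the vinyl group and the tertiary allylic ether.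

Compound list
1 | (E)-geranylacetone, (5E)-6,10-dimethylundeca-5,9-dien-2-one | CC(=O)CC/C=C(\C)CCC=C(C)C | starting material
2 | geranylacetone ethylene ketal | CC1(OCCO1)CC/C=C(\C)CCC=C(C)C | intermediate
3 | terminal bromohydrin (secondary bromide, tertiary alcohol; racemic) | CC1(OCCO1)CC/C=C(\C)CCC(Br)C(C)(C)O | intermediate
4 | terminal epoxide ketal (racemic) | CC1(OCCO1)CC/C=C(\C)CCC2OC2(C)C | intermediate
5 | (4E)-4-methyl-7-(2-methyl-1,3-dioxolan-2-yl)hept-4-enal | CC1(OCCO1)CC/C=C(\C)CCC=O | intermediate
6 | (+)-8-phenylmenthol, (1S,2R,5S)-5-methyl-2-(2-phenylpropan-2-yl)cyclohexan-1-ol | CC(C)(c1ccccc1)[C@H]1CC[C@H](C)C[C@@H]1O | starting material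
7 | propionyl chloride | CCC(=O)Cl | starting material
8 | (+)-8-phenylmenthyl propionate | CCC(=O)O[C@H]1C[C@@H](C)CC[C@@H]1C(C)(C)c1ccccc1 | intermediate
9 | β-hydroxy ester (aldol, mixture at C5 and C10) | CC1(OCCO1)CC/C=C(\C)CCC(O)C(C)C(=O)O[C@H]2C[C@@H](C)CC[C@@H]2C(C)(C)c2ccccc2 | intermediate
10 | (+)-8-phenylmenthyl α-methyl β-keto ester (C10 epimers) | CC1(OCCO1)CC/C=C(\C)CCC(=O)C(C)C(=O)O[C@H]2C[C@@H](C)CC[C@@H]2C(C)(C)c2ccccc2 | intermediate
11 | keto γ-lactone (8S,9R,10S; C1, O8, C11 α) | CC1(OCCO1)CC[C@@H]2[C@]3(C)C(=O)O[C@@]2(C)CCC3=O | intermediate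
12 | C5 enol triflate of 11 | CC1(OCCO1)CC[C@@H]2[C@]3(C)C(=O)O[C@@]2(C)CC=C3OS(=O)(=O)C(F)(F)F | intermediate
13 | 2-bromoisobutyryl bromide | CC(C)(Br)C(=O)Br | starting material
14 | 2-(trimethylsilyl)ethanol | C[Si](C)(C)CCO | starting material
15 | TMSE 2-bromo-2-methylpropanoate | CC(C)(Br)C(=O)OCC[Si](C)(C)C | intermediate
16 | zinc enolate (Reformatsky reagent) of 15 | C[Si](C)(C)CCOC(=O)C(C)(C)[Zn]Br | intermediate
17 | ene lactone with C(CH3)2CO2TMSE on C5 (C5=C6) | CC1(OCCO1)CC[C@@H]2[C@]3(C)C(=O)O[C@@]2(C)CC=C3C(C)(C)C(=O)OCC[Si](C)(C)C | intermediate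
18 | γ-lactol of 17 (anomers) | CC1(OCCO1)CC[C@@H]2[C@]3(C)C(O)O[C@@]2(C)CC=C3C(C)(C)C(=O)OCC[Si](C)(C)C | intermediate
19 | ene diol (C1H2OH and C8–OH α) | CC1(OCCO1)CC[C@@H]2[C@](C)(CO)C(=CC[C@]2(C)O)C(C)(C)C(=O)OCC[Si](C)(C)C | intermediate
20 | saturated diol (H5 α, C4 arm β) | CC1(OCCO1)CC[C@@H]2[C@](C)(CO)[C@@H](C(C)(C)C(=O)OCC[Si](C)(C)C)CC[C@]2(C)O | intermediate
21 | C1 aldehyde | CC1(OCCO1)CC[C@@H]2[C@](C)(C=O)[C@@H](C(C)(C)C(=O)OCC[Si](C)(C)C)CC[C@]2(C)O | intermediate
22 | TMSE enol ether (E/Z) | CC1(OCCO1)CC[C@@H]2[C@](C)(C=COCC[Si](C)(C)C)[C@@H](C(C)(C)C(=O)OCC[Si](C)(C)C)CC[C@]2(C)O | intermediate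
23 | bis-TMSE ester ketal | CC1(OCCO1)CC[C@@H]2[C@](C)(CC(=O)OCC[Si](C)(C)C)[C@@H](C(C)(C)C(=O)OCC[Si](C)(C)C)CC[C@]2(C)O | intermediate
24 | C13 methyl ketone | CC(=O)CC[C@@H]1[C@](C)(CC(=O)OCC[Si](C)(C)C)[C@@H](C(C)(C)C(=O)OCC[Si](C)(C)C)CC[C@]1(C)O | intermediate
25 | (E)-enoate | CCOC(=O)/C=C(\C)CC[C@@H]1[C@](C)(CC(=O)OCC[Si](C)(C)C)[C@@H](C(C)(C)C(=O)OCC[Si](C)(C)C)CC[C@]1(C)O | intermediate
26 | (E)-allylic alcohol | OC/C=C(\C)CC[C@@H]1[C@](C)(CC(=O)OCC[Si](C)(C)C)[C@@H](C(C)(C)C(=O)OCC[Si](C)(C)C)CC[C@]1(C)O | intermediate
27 | (13R,14R)-epoxy alcohol | OC[C@H]1O[C@]1(C)CC[C@@H]2[C@](C)(CC(=O)OCC[Si](C)(C)C)[C@@H](C(C)(C)C(=O)OCC[Si](C)(C)C)CC[C@]2(C)O | intermediate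
28 | half B diol (13S,14R), ring C closed | OC[C@@H](O)[C@]1(C)CC[C@@H]2[C@](C)(CC(=O)OCC[Si](C)(C)C)[C@@H](C(C)(C)C(=O)OCC[Si](C)(C)C)CC[C@]2(C)O1 | intermediate
29 | (13S,14S)-epoxy alcohol | OC[C@@H]1O[C@@]1(C)CC[C@@H]2[C@](C)(CC(=O)OCC[Si](C)(C)C)[C@@H](C(C)(C)C(=O)OCC[Si](C)(C)C)CC[C@]2(C)O | intermediate
30 | half A diol (13R,14S), ring C closed | OC[C@H](O)[C@@]1(C)CC[C@@H]2[C@](C)(CC(=O)OCC[Si](C)(C)C)[C@@H](C(C)(C)C(=O)OCC[Si](C)(C)C)CC[C@]2(C)O1 | intermediate
31 | half A vinyl bis-TMSE ester (13R) | C=C[C@@]1(C)CC[C@@H]2[C@](C)(CC(=O)OCC[Si](C)(C)C)[C@@H](C(C)(C)C(=O)OCC[Si](C)(C)C)CC[C@]2(C)O1 | intermediate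
32 | half A C2 acid, C3 TMSE ester | C=C[C@@]1(C)CC[C@@H]2[C@](C)(CC(=O)O)[C@@H](C(C)(C)C(=O)OCC[Si](C)(C)C)CC[C@]2(C)O1 | intermediate
33 | tris-TMSE protected dimer | C=C[C@@]1(C)CC[C@@H]2[C@](C)(CC(=O)OC[C@@H](O)[C@]3(C)CC[C@@H]4[C@](C)(CC(=O)OCC[Si](C)(C)C)[C@@H](C(C)(C)C(=O)OCC[Si](C)(C)C)CC[C@]4(C)O3)[C@@H](C(C)(C)C(=O)OCC[Si](C)(C)C)CC[C@]2(C)O1 | intermediate
34 | CNP0271961.3 | C=C[C@@]1(C)CC[C@@H]2[C@](C)(CC(=O)OC[C@@H](O)[C@]3(C)CC[C@@H]4[C@](C)(CC(=O)O)[C@@H](C(C)(C)C(=O)O)CC[C@]4(C)O3)[C@@H](C(C)(C)C(=O)O)CC[C@]2(C)O1 | target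

Total step count: 24. Longest linear sequence: 21 steps (1, 2, 3, 5, 6, 7, 8, 10–18, 20–24).

Steps most likely to fail

**Step 7 (labelled).**
- What may go wrong: release of the hindered alkoxy group from the dioxacarbenium ion may be slower than its reversal and proton loss from the C8 cation. The acid may open the dioxolane. Shielding of the radical face may be incomplete, which chromatography can no longer correct once the auxiliary has left.
- Fallback with known chemistry, from 10 back to 11: 10 is oxidized with Mn(OAc)3·2H2O and Cu(OAc)2·H2O in AcOH. In this established variant divalent copper turns the tertiary C8 radical into the exocyclic olefin and the auxiliary stays on, giving the alkene keto ester F1, whose diastereomers can be separated.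
- LiAlH4 in Et2O removes the auxiliary reductively and gives the ene diol F2.
- Hg(OAc)2 in THF closes the axial C1 hydroxyl onto C8, which is possible only 1,3-cis, to give the organomercurial F3. NaBH4/NaOH then demercurates it to the bicyclic ether alcohol F4.
- RuCl3 (cat.)/NaIO4 oxidizes the ether CH2 to the lactone carbonyl and the C5 carbinol to the ketone, which gives 11.

**Step 10.**
- What may go wrong: transmetalation and reductive elimination at a palladium centre that carries a neopentyl-type alkenyl group and a tertiary enolate may be too slow. Reduction of the triflate or protonation of the zinc enolate would then take over.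
- Fallback, from 11 (bypassing 12) back to 17: the bond is made by carbonyl addition instead of cross-coupling. The zinc enolate 16 is added to the C5 ketone of 11 in refluxing THF (classical Reformatsky addition, from the open β face) to give the β-hydroxy ester F5.
- SOCl2/pyridine at 0 °C dehydrates F5. Only the C5=C6 olefin can form because C4 and C10 are quaternary, which gives 17.

**Step 12.**
- What may go wrong: the olefin, flanked by two quaternary carbons, may not reach the iridium centre. Decay of the catalyst to inactive clusters may outrun turnover, or undirected delivery of hydrogen to the β face may compete.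
- Fallback, from 11 back to 20 (bypassing steps 8 and 10–12): C4–C5 and the C5 stereocentre are made together by a suprafacial sigmatropic shift.
- IBX in DMSO dehydrogenates 11 to the enone F6. t-BuOOH/DBU epoxidizes its β face to give the epoxy ketone F7, and Wharton transposition (N2H4·H2O, AcOH, MeOH) gives the 7β-allylic alcohol F8 with C5=C6.
- Isobutyryl chloride/pyridine gives the isobutyrate F9. LiN(i-Pr)2/Me3SiCl forms the silyl ketene acetal F10, which on warming undergoes Ireland–Claisen rearrangement on the β face to the silyl ester F11. Work-up hydrolyses F11 to the acid F12 (C4 arm β, H5 α, C6=C7).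
- Mitsunobu esterification with 14 (PPh3, DIAD) gives the TMSE ester F13, and H2 over Pd/C saturates the unhindered C6=C7 olefin to the saturated lactone F14.
- Reduction as in step 11, through the lactol F15, gives 20.

Further compounds
F1 | step 7 | alkene keto ester (C8=C17, auxiliary retained) | CC1(OCCO1)CC[C@H]2C(=C)CCC(=O)[C@@]2(C)C(=O)O[C@H]3C[C@@H](C)CC[C@@H]3C(C)(C)c3ccccc3
F2 | step 7 | ene diol (C1H2OH, C5–OH epimers) | CC1(OCCO1)CC[C@H]2C(=C)CCC(O)[C@@]2(C)CO
F3 | step 7 | organomercurial (C17–HgOAc) | CC1(OCCO1)CC[C@@H]2[C@]3(C)CO[C@@]2(C[Hg]OC(C)=O)CCC3O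
F4 | step 7 | bicyclic ether alcohol | CC1(OCCO1)CC[C@@H]2[C@]3(C)CO[C@@]2(C)CCC3O
F5 | step 10 | β-hydroxy ester (C4 arm β, C5–OH α) | CC1(OCCO1)CC[C@@H]2[C@]3(C)C(=O)O[C@@]2(C)CC[C@]3(O)C(C)(C)C(=O)OCC[Si](C)(C)C
F6 | step 12 | enone (C6=C7) | CC1(OCCO1)CC[C@@H]2[C@]3(C)C(=O)O[C@@]2(C)C=CC3=O
F7 | step 12 | 6β,7β-epoxy ketone | CC1(OCCO1)CC[C@@H]2[C@]3(C)C(=O)O[C@@]2(C)[C@@H]4O[C@@H]4C3=O
F8 | step 12 | 7β-allylic alcohol (C5=C6) | CC1(OCCO1)CC[C@@H]2[C@]3(C)C(=O)O[C@@]2(C)[C@H](O)C=C3
F9 | step 12 | isobutyrate | CC1(OCCO1)CC[C@@H]2[C@]3(C)C(=O)O[C@@]2(C)[C@H](OC(=O)C(C)C)C=C3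
F10 | step 12 | silyl ketene acetal | CC1(OCCO1)CC[C@@H]2[C@]3(C)C(=O)O[C@@]2(C)[C@H](OC(O[Si](C)(C)C)=C(C)C)C=C3
F11 | step 12 | silyl ester | CC1(OCCO1)CC[C@@H]2[C@]3(C)C(=O)O[C@@]2(C)C=C[C@@H]3C(C)(C)C(=O)O[Si](C)(C)C
F12 | step 12 | acid (C4 arm β, C6=C7) | CC1(OCCO1)CC[C@@H]2[C@]3(C)C(=O)O[C@@]2(C)C=C[C@@H]3C(C)(C)C(=O)O
F13 | step 12 | TMSE ester | CC1(OCCO1)CC[C@@H]2[C@]3(C)C(=O)O[C@@]2(C)C=C[C@@H]3C(C)(C)C(=O)OCC[Si](C)(C)C
F14 | step 12 | saturated lactone | CC1(OCCO1)CC[C@@H]2[C@]3(C)C(=O)O[C@@]2(C)CC[C@@H]3C(C)(C)C(=O)OCC[Si](C)(C)C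
F15 | step 12 | lactol (anomers) | CC1(OCCO1)CC[C@@H]2[C@]3(C)C(O)O[C@@]2(C)CC[C@@H]3C(C)(C)C(=O)OCC[Si](C)(C)C
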